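**Retrosynthetic overview**
- The C9 acetate (enone α'-acetoxylation), the C4 senecioate (acylation) and the C4 hydroxyl (ketone reduction) are installed last, on a spiro[4.5]dec-6-ene-4,8-dione.
- Key disconnection: C4-C5 and C5-C10 are both cut at the spiro carbon, which gives an acyclic cross-conjugated dienone acid. In the forward direction both bonds form in one pot. Ring A closes first by a vinylogous Dieckmann-type acylation, and ring B closes second by a 6-endo Michael/6π closure.
- The dienone acid comes from a keto acid by two-carbon homologation (HWE with a Weinreb phosphonate) and addition of propenyl Grignard reagent.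
- The keto acid comes from (+)-limonene oxide by oxidative ring cleavage. Its single stereocentre (future C2) relays to C5 and C10, then to C4 and C9.

Assumption: spirovetivane-type atom labels are used throughout, also for the open-chain precursors (C1-C4 = ring A, C5 = spiro carbon, C6-C10 = ring B; C4 carries the senecioate and C9 the acetate).

**Step 1**
Reactants: 1 (+)-limonene oxide, (4R)-1,2-epoxy-p-menth-8-ene (commercial cis/trans mixture)
Product: 2 (3R)-6-oxo-3-(prop-1-en-2-yl)heptanal
Conditions: H5IO6 (1.1 equiv), THF/H2O 4:1, 0 °C to rt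
Reagents that add atoms: water, O
Why: Epoxide hydrolysis followed by Malaprade glycol cleavage converts both epoxide diastereomers into the same keto aldehyde, leaves the 1,1-disubstituted alkene alone and carries the (R) centre (future C2) through unchanged.

**Step 2**
Reactants: 2 (3R)-6-oxo-3-(prop-1-en-2-yl)heptanal
Product: 3 (3R)-6-oxo-3-(prop-1-en-2-yl)heptanoic acid
Conditions: NaClO2, NaH2PO4, 2-methylbut-2-ene, t-BuOH/H2O, rt
Reagents that add atoms: sodium chlorite, [Na+].[O-]Cl=O
Why: Pinnick oxidation takes only the aldehyde to the acid, and 2-methylbut-2-ene scavenges HOCl so that the isopropenyl group and the non-epimerisable C2 centre survive.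

**Step 3**
Reactants: 3 (3R)-6-oxo-3-(prop-1-en-2-yl)heptanoic acid; 4 diethyl [2-(methoxy(methyl)amino)-2-oxoethyl]phosphonate
Product: 5 (3R,6E)-8-[methoxy(methyl)amino]-6-methyl-8-oxo-3-(prop-1-en-2-yl)oct-6-enoic acid (E major, E/Z mixture used)
Conditions: NaH (2.3 equiv), THF, 0 °C to reflux; 1 M HCl work-up
Reagents that add atoms: none
Why: Horner-Wadsworth-Emmons olefination of the methyl ketone (the carboxylate is inert) builds C6=C7; no stereocentre forms, and the E/Z ratio does not matter because this bond loses its geometry in the dienolates of step 5.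

**Step 4**
Reactants: 5 Weinreb amide acid; 6 prop-1-enylmagnesium bromide, CH3CH=CHMgBr (commercial E/Z mixture)
Product: 7 (3R,6E,9E)-6-methyl-8-oxo-3-(prop-1-en-2-yl)undeca-6,9-dienoic acid
Conditions: CH3CH=CHMgBr (2.3 equiv), THF, −40 to 0 °C; cold 1 M HCl quench
Reagents that add atoms: none
Why: In this Weinreb ketone synthesis the first equivalent of Grignard reagent parks the acid as its unreactive carboxylate, the second gives the chelated adduct that collapses to the cross-conjugated dienone only on acidic quench, and Z-propenyl material is funnelled to E in step 5.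

**Step 5 (key step)**
Reactants: 7 dienone acid; 8 1,1'-carbonyldiimidazole (CDI)
Product: 11 (2R,5S,10S)-6,10-dimethyl-2-(prop-1-en-2-yl)spiro[4.5]dec-6-ene-4,8-dione (C10 methyl cis to C4 on ring B; C10 trans to the isopropenyl group on ring A), via acyl imidazolide 9 (not isolated), via alkenyl cyclopentanone 10 (not isolated)
Conditions: CDI (1.05 equiv), THF, rt; dilute to 0.01 M, KN(SiMe3)2 (2.1 equiv), −78 to 0 °C; AcOH (2.1 equiv), then 65 °C
Reagents that add atoms: none
Why: Proposed new method: the base reversibly forms all extended dienolates of 9, but only the C5 dienolate can close a five-membered ring on the acyl imidazole (vinylogous Dieckmann-type 5-exo-trig C-acylation, driven by deprotonation of the very acidic C5-H of 10); after buffering, the enol(ate) of 10 closes C5-C10 by a 6-endo-trig Michael addition with disrotatory 6π geometry, in which the ring carbonyl C4 sits outside (next to the C6 methyl), C1H2 sits inside and the E-propenyl methyl sits outside, so C10-CH3 ends cis to C4, and C10 adds to the cyclopentanone face opposite the C2 isopropenyl group, which sets C5 and C10; the closest known types are the Dieckmann condensation, the second (6-endo-trig) step of [5+1] double Michael annulations of active methylene compounds with divinyl ketones, and the 6π electrocyclisation of acyl-substituted hexatrienes.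

**Step 6**
Reactants: 11 spiro enedione
Product: 12 (2R,4S,5S,10S)-4-hydroxy-6,10-dimethyl-2-(prop-1-en-2-yl)spiro[4.5]dec-6-en-8-one
Conditions: NaBH4 (0.5 equiv), MeOH/CH2Cl2 1:1, −78 to −40 °C
Reagents that add atoms: none
Why: In this chemoselective 1,2-reduction NaBH4 attacks a saturated five-ring ketone next to a quaternary carbon faster than a β,β-disubstituted conjugated enone (the androstenedione-to-testosterone selectivity), and hydride enters from the ring A face flanked by the flat sp2 carbon C6, opposite the pseudoaxial C10 methine whose methyl leans under C4, so the hydroxyl (4S) ends cis to C10 and trans to the isopropenyl group.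

**Step 7**
Reactants: 12 hydroxy enone; 13 3-methylbut-2-enoyl chloride (senecioyl chloride)
Product: 14 (2R,4S,5S,10S)-6,10-dimethyl-8-oxo-2-(prop-1-en-2-yl)spiro[4.5]dec-6-en-4-yl 3-methylbut-2-enoate
Conditions: pyridine, DMAP (0.2 equiv), CH2Cl2, 0 to 40 °C
Reagents that add atoms: none
Why: DMAP-catalysed acylation of the hindered secondary alcohol proceeds with retention at C4, and pyridine rather than a trialkylamine avoids the vinylketene path that would deconjugate the senecioyl group.

**Step 8**
Reactants: 14 senecioate enone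
Product: 15 target, (2R,4S,5S,9S,10R)-9-acetoxy-6,10-dimethyl-8-oxo-2-(prop-1-en-2-yl)spiro[4.5]dec-6-en-4-yl 3-methylbut-2-enoate
Conditions: Mn(OAc)3·2H2O (3 equiv), benzene, reflux (Dean-Stark)
Reagents that add atoms: manganese triacetate, [Mn+3].CC(=O)[O-].CC(=O)[O-].CC(=O)[O-]
Why: α'-Acetoxylation of the enone through its trivalent manganese enolate/α'-keto radical can only occur at C9 (C5 is quaternary, and esters and isolated alkenes are inert at 80 °C); acetate arrives anti to the C10 methyl, and any cis isomer epimerises in the AcOH formed to the trans-diequatorial (9S) acetate.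

**Compound list**
1 | (+)-limonene oxide, (4R), cis/trans mixture | CC12OC1C[C@@H](CC2)C(C)=C | starting material
2 | (3R)-6-oxo-3-(prop-1-en-2-yl)heptanal | O=CC[C@@H](CCC(C)=O)C(C)=C | intermediate
3 | (3R)-6-oxo-3-(prop-1-en-2-yl)heptanoic acid | OC(=O)C[C@@H](CCC(C)=O)C(C)=C | intermediate
4 | diethyl [2-(methoxy(methyl)amino)-2-oxoethyl]phosphonate | CCOP(=O)(CC(=O)N(C)OC)OCC | starting material
5 | (3R,6E)-8-[methoxy(methyl)amino]-6-methyl-8-oxo-3-(prop-1-en-2-yl)oct-6-enoic acid | OC(=O)C[C@@H](CC/C(C)=C/C(=O)N(C)OC)C(C)=C | intermediate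
6 | prop-1-enylmagnesium bromide | C/C=C/[Mg]Br | starting material
7 | (3R,6E,9E)-6-methyl-8-oxo-3-(prop-1-en-2-yl)undeca-6,9-dienoic acid | OC(=O)C[C@@H](CC/C(C)=C/C(=O)/C=C/C)C(C)=C | intermediate
8 | 1,1'-carbonyldiimidazole | O=C(n1ccnc1)n1ccnc1 | starting material
9 | acyl imidazolide of 7 | O=C(C[C@@H](CC/C(C)=C/C(=O)/C=C/C)C(C)=C)n1ccnc1 | intermediate
10 | (4R)-2-[(5E)-4-oxohepta-2,5-dien-2-yl]-4-(prop-1-en-2-yl)cyclopentan-1-one (C5 and C6=C7 mobile) | C=C(C)[C@H]1CC(=O)C(C1)C(C)=CC(=O)/C=C/C | intermediate
11 | (2R,5S,10S)-6,10-dimethyl-2-(prop-1-en-2-yl)spiro[4.5]dec-6-ene-4,8-dione | C=C(C)[C@H]1CC(=O)[C@]2(C1)C(C)=CC(=O)C[C@@H]2C | intermediate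
12 | (2R,4S,5S,10S)-4-hydroxy-6,10-dimethyl-2-(prop-1-en-2-yl)spiro[4.5]dec-6-en-8-one | C=C(C)[C@H]1C[C@H](O)[C@]2(C1)C(C)=CC(=O)C[C@@H]2C | intermediate
13 | 3-methylbut-2-enoyl chloride | CC(C)=CC(=O)Cl | starting material
14 | (2R,4S,5S,10S)-6,10-dimethyl-8-oxo-2-(prop-1-en-2-yl)spiro[4.5]dec-6-en-4-yl 3-methylbut-2-enoate | C=C(C)[C@H]1C[C@H](OC(=O)C=C(C)C)[C@]2(C1)C(C)=CC(=O)C[C@@H]2C | intermediate
15 | CNP0218315.1 | C=C(C)[C@H]1C[C@H](OC(=O)C=C(C)C)[C@]2(C1)C(C)=CC(=O)[C@@H](OC(C)=O)[C@@H]2C | target

**Total step count:** 8. **Longest linear sequence:** 8 (compounds 4, 6, 8 and 13 are purchased).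

**Steps most likely to fail**

Step 5. The risks are that γ-acylation loses to side reactions, that the Michael equilibrium is only marginally favourable, or that facial selectivity is poor. The fallback sets out from keto acid 3 and returns at 11. It builds the rings one after the other and uses a Diels-Alder reaction for ring B.
- CDI gives the acyl imidazolide F1.
- KN(SiMe3)2 under equilibrating conditions closes it to 2-acetyl-4-isopropenylcyclopentanone F2.
- Ac2O/DMAP traps the exocyclic enol as the enol acetate F3.
- This s-cis-locked alkylidene ketone is combined under EtAlCl2 catalysis with the silyloxydiene F4, made from pent-3-en-2-one with Me3SiOTf and Et3N.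
- Endo addition (C4=O under the diene) on the face opposite the isopropenyl group gives the cycloadduct F5 with the same C5/C10 configuration.
- Dilute HCl followed by DBU removes the silyl group and AcOH to give 11.

Step 6. The risks are the wrong C4 epimer or competing enone reduction. The fallback sets out from 11 and returns at 12.
- t-BuMe2SiOTf/Et3N silylates the more Lewis basic enone carbonyl to the silyl dienol ether F6.
- The only remaining ketone is reduced under catalyst control with (R)-Me-CBS oxazaborolidine and catecholborane (quaternary C5 as the large group, C3H2 as the small group) to the hydroxy dienol ether F7.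
- HF·pyridine releases enone 12.

Step 8. The risk is that radical acetoxylation attacks the alkenes or gives a low yield. The fallback sets out from 14 and returns at 15 by ionic enolate oxidation.
- LiN(SiMe3)2/Me3SiCl gives the kinetic trimethylsilyl dienol ether F8.
- One equivalent of dimethyldioxirane at −78 °C (Rubottom oxidation, anti to the C10 methyl) gives the hydroxy enone F9.
- Ac2O/DMAP gives 15.

**Further compounds**
F1 | step 5 | acyl imidazolide of 3 | O=C(C[C@@H](CCC(C)=O)C(C)=C)n1ccnc1
F2 | step 5 | (4R)-2-acetyl-4-(prop-1-en-2-yl)cyclopentan-1-one | C=C(C)[C@H]1CC(=O)C(C1)C(C)=O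
F3 | step 5 | 1-[(4R)-2-oxo-4-(prop-1-en-2-yl)cyclopentylidene]ethyl acetate | C=C(C)[C@H]1CC(=O)C(C1)=C(C)OC(C)=O
F4 | step 5 | (3E)-2-(trimethylsilyloxy)penta-1,3-diene | C=C(O[Si](C)(C)C)/C=C/C
F5 | step 5 | 6-acetoxy-6,10-dimethyl-2-(prop-1-en-2-yl)-8-(trimethylsilyloxy)spiro[4.5]dec-8-en-4-one | C=C(C)[C@H]1CC(=O)[C@]2(C1)C(C)(OC(C)=O)CC(O[Si](C)(C)C)=C[C@@H]2C
F6 | step 6 | 8-(tert-butyldimethylsilyloxy)-6,10-dimethyl-2-(prop-1-en-2-yl)spiro[4.5]deca-6,8-dien-4-one | C=C(C)[C@H]1CC(=O)[C@]2(C1)C(C)=CC(O[Si](C)(C)C(C)(C)C)=C[C@@H]2C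
F7 | step 6 | (4S)-8-(tert-butyldimethylsilyloxy)-6,10-dimethyl-2-(prop-1-en-2-yl)spiro[4.5]deca-6,8-dien-4-ol | C=C(C)[C@H]1C[C@H](O)[C@]2(C1)C(C)=CC(O[Si](C)(C)C(C)(C)C)=C[C@@H]2C
F8 | step 8 | 8-(trimethylsilyloxy) dienol ether of 14 | C=C(C)[C@H]1C[C@H](OC(=O)C=C(C)C)[C@]2(C1)C(C)=CC(O[Si](C)(C)C)=C[C@@H]2C
F9 | step 8 | (9S)-9-hydroxy derivative of 14 | C=C(C)[C@H]1C[C@H](OC(=O)C=C(C)C)[C@]2(C1)C(C)=CC(=O)[C@@H](O)[C@@H]2C
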